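The amounts say that red, blue, violet and teal each hold 3.00 reagent per substrate, and that each substrate takes up two reagent on its way to bis adduct.

in all of them: reagent 0.174 M

|  | substrate | temperature | remark | time |
|---|---|---|---|---|
| cedar | 0.12 M | 60 °C | run made earlier |  |
| red | 0.058 M | 60 °C |  | 8.0 min |
| blue | 0.058 M | 40 °C |  | 8.0 min |
| violet | 0.058 M | 80 °C |  | 8.0 min |
| teal | 0.058 M |  | at 80 °C until 1.5 min, from then on at 40 °C | 8.0 min |

- cedar (time / s: bis adduct / %, substrate / %): 10.0: 3.5, 79.2; 15.0: 5.4, 71.0; 20.0: 8.8, 63.4; 30.0: 14.5, 52.8; 50.0: 22.1, 41.3

(standard deviation of a reading: 1 percentage point)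

- for bis adduct the crystals are counted in
- as a solid, counted per litre of solution: crystals
- steps thought possible: substrate + reagent -> mono adduct; reagent + mono adduct -> bis adduct; crystals <-> bis adduct; bis adduct <-> isomer of the product
- the earlier runs do not show what temperature does; that part of a forecast is a guess

- the flask with the highest amount of bis adduct, in percent of the substrate charged ("all alike" if they lie within 1.5 percentage points) (red / blue / violet / teal / all alike)
- final bis adduct, as a percentage of the substrate charged, in red
- final bis adduct, as a percentage of the substrate charged, in blue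
- final bis adduct, as a percentage of the substrate charged, in violet
- final bis adduct, as a percentage of the substrate charged, in teal

I define the clock τ as ln(substrate charged / substrate left). My zero of the scale is the symmetric case, with both additions equally fast. They then run on one clock whatever the reagent does, so mono adduct is τe^(−τ). The passed share P, the part of the charge through both additions, is P = 1 − (1 + τ)e^(−τ).

Cedar's first reading shows the substrate losing 1.40 min⁻¹ of itself, a pseudo-first-order constant s read with the scatter of that reading. Red has cedar's reagent charge and cedar's temperature, so I start it at the same s. Its rate then slows by two factors. Red's reagent can fall by a factor of 3.00 at most, which leaves a floor frequency of 0.466 min⁻¹. On that floor red's clock reaches 3.73 at 8.0 min. The substrate's own factor is then 41.7, so on that floor red's rate ends down by 125. My commitment is the floor passed share of red, 88.7%.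

| Case | τ | P | bis adduct read |
|---|---|---|---|
| cedar, 20.0 s | 0.456 | 7.71% | 8.8% |
| cedar, 50.0 s | 0.884 | 22.2% | 22.1% |
| red, 8.0 min, floor | 3.73 | 88.7% | asked |

Cedar's bis adduct readings at these two times lie near P, with a scatter of 1 percentage point. The earlier runs do not show what temperature does, so I reckon no further flask.

The forecast names teal as highest. It gives red 87% (70% to 98%), blue 62% (40% to 80%), violet 78% (50% to 98%) and teal 90% (75% to 98%). Its words are: “Teal makes about 85% quickly, then finishes cool with little isomerisation, so it is probably highest, narrowly over red.” Its figures are bis adduct, while mine is a passed share.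

The flasks give red 24.3%, blue 55.5%, violet 27.3% and teal 24.8%, so blue is highest.

    substrate + reagent → mono adduct (k = 0.160 L mol⁻¹ s⁻¹, Ea = 42.0 kJ mol⁻¹)
    reagent + mono adduct → bis adduct (k = 0.240 L mol⁻¹ s⁻¹, Ea = 60.0 kJ mol⁻¹)
    crystals ⇌ bis adduct, rate k3*(cs3 - [bis adduct]) while solid is left; crystals form when [bis adduct] > cs3 (solubility = 2.20 mM, k = 3.60 s⁻¹)
    bis adduct ⇌ isomer of the product (K = 24.0, k = 0.0880 s⁻¹, Ea = 75.0 kJ mol⁻¹, ΔH = −11.0 kJ mol⁻¹)
    (constants at 60 °C)

Red's substrate of 0.293% reads a clock of 5.83, above my floor, and a passed share of 98.0%, above 88.7%. Red holds bis adduct 24.3% and isomer of the product 74.9%, together 99.2%. A neighbour of red, with the same amounts and time but run at 35 °C, has substrate 8.05%, a clock of 2.52 and a passed share of 71.7%. It holds bis adduct 52.6% and isomer of the product 15.8%, together 68.4%.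

All runs were generated by integration for an exercise; noise was put on by code.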